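## Retrosynthetic overview

1. Structural feature: in the 1,2-dioxolane O1–O2–C3–C4–C5, the only ring CH2 (C4) lies between two fully substituted peroxy carbons. C5 (methyl + 2-methyl-10-phenyldecyl) maps onto the carbonyl carbon of a methyl ketone raised to a peroxycarbenium ion. C4–C3 (methyl + two-carbon arm) maps onto the CH2=C unit of an isoprenol ether.
2. Acid ⇒ primary alcohol ⇒ TBDPS ether. Dioxolane ⇒ (C4–C5 and O2–C3) triethylsilyl peroxyketal of (4R)-4-methyl-12-phenyldodecan-2-one + O-TBDPS isoprenol.
3. Silyl peroxyketal ⇒ α-methoxy hydroperoxide ⇒ (ozonolysis in MeOH) 1,1-disubstituted alkene ⇒ methyl ketone.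
4. Methyl ketone ⇒ (R)-citronellal (source of the side-chain stereocentre C2') + MeMgBr + 5-phenylpentyl ylide (ozonolysis, Wittig, hydrogenation, oxidation).
5. Ring order: the benzene ring is bought. The dioxolane is the only ring made, in one late operation.

Key step: step 11

Remarks and assumptions:
- The carbinol centre in 2, 3, 4, 8 and 9 and the ketal centre in 13 and 14 are carried as epimer mixtures, because both centres become sp2 later.
- Absolute configuration rests on commercial (R)-citronellal of high enantiomeric purity.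
- The C3 descriptor changes from S (19, 20) to R (21, 22) only through a change of CIP priorities, not through inversion.
- All peroxides are handled on a small scale behind a shield.

## Route

Step 1
Reactants: 1 (R)-citronellal
Product: 2 (4R)-4,8-dimethylnon-7-en-2-ol (C2 epimers)
Conditions: MeMgBr (1.2 equiv), Et2O, 0 °C; sat. aq NH4Cl
Reagents that add atoms: methylmagnesium bromide, C[Mg]Br
Why: Grignard 1,2-addition to an unhindered aldehyde is reliable, the methyl-bearing centre is β to the carbonyl and cannot epimerise, and the new carbinol centre forms unselectively, which is harmless because step 6 oxidises it.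

Step 2
Reactants: 2 (4R)-4,8-dimethylnon-7-en-2-ol
Product: 4 (4R)-6-hydroxy-4-methylheptanal (C6 epimers), via secondary ozonide 3 (not isolated)
Conditions: O3/O2, CH2Cl2, −78 °C; PPh3, −78 °C → rt
Reagents that add atoms: ozone, [O-][O+]=O
Why: Criegee ozonolysis cleaves the only C=C bond, and phosphine reduction of the ozonide releases the aldehyde without touching the secondary alcohol or the C4 centre.

Step 3
Reactants: 5 (5-bromopentyl)benzene
Product: 6 triphenyl(5-phenylpentyl)phosphonium bromide
Conditions: PPh3, MeCN, reflux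
Reagents that add atoms: triphenylphosphine, c1ccc(cc1)P(c1ccccc1)c1ccccc1
Why: SN2 quaternisation of triphenylphosphine by an unhindered primary bromide should give the crystalline Wittig salt.

Step 4
Reactants: 4 (4R)-6-hydroxy-4-methylheptanal; 6 triphenyl(5-phenylpentyl)phosphonium bromide
Product: 8 (4R,7Z)-4-methyl-12-phenyldodec-7-en-2-ol (C2 epimers), via phosphonium ylide 7 (not isolated)
Conditions: 6 (2.3 equiv), NaHMDS (2.2 equiv), THF, 0 °C; then 4, −78 °C → rt
Reagents that add atoms: none
Why: Wittig olefination with an excess of a non-stabilised ylide tolerates a free hydroxyl group (as in lactol olefinations) and should give mainly the Z alkene, whose geometry is irrelevant because it is hydrogenated next.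

Step 5
Reactants: 8 (4R,7Z)-4-methyl-12-phenyldodec-7-en-2-ol
Product: 9 (4R)-4-methyl-12-phenyldodecan-2-ol (C2 epimers)
Conditions: H2 (1 atm), 10% Pd/C, EtOAc, rt
Reagents that add atoms: none
Why: Heterogeneous catalytic hydrogenation saturates the disubstituted alkene under conditions that leave the benzene ring, the non-benzylic alcohol and the remote C4 centre unchanged.

Step 6
Reactants: 9 (4R)-4-methyl-12-phenyldodecan-2-ol
Product: 10 (4R)-4-methyl-12-phenyldodecan-2-one
Conditions: TPAP (5 mol %), NMO (1.5 equiv), 4 Å MS, CH2Cl2, rt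
Reagents that add atoms: none
Why: Ley–Griffith oxidation converges both carbinol epimers on one ketone under neutral conditions, and the C4 centre is β to the carbonyl and therefore not enolisable.

Step 7
Reactants: 10 (4R)-4-methyl-12-phenyldodecan-2-one
Product: 11 (4R)-2,4-dimethyl-12-phenyldodec-1-ene
Conditions: Ph3PCH3Br (1.5 equiv), KOt-Bu (1.4 equiv), THF, 0 °C → rt
Reagents that add atoms: methyltriphenylphosphonium bromide, [Br-].C[P+](c1ccccc1)(c1ccccc1)c1ccccc1
Why: Wittig methylenation of an unhindered methyl ketone is reliable and installs a CH2 terminus that serves only as the departing fragment of the next ozonolysis.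

Step 8
Reactants: 11 (4R)-2,4-dimethyl-12-phenyldodec-1-ene
Product: 13 (4R)-2-methoxy-4-methyl-12-phenyldodecan-2-yl hydroperoxide (C2 epimers), via carbonyl oxide 12 (not isolated)
Conditions: O3/O2, CH2Cl2–MeOH, −78 °C, Sudan Red 7B end point; N2 purge, no reductant; rapid SiO2 filtration
Reagents that add atoms: ozone, [O-][O+]=O; methanol, CO
Why: Criegee ozonolysis of a 1,1-dialkyl alkene fragments toward the more substituted carbonyl oxide plus formaldehyde, methanol traps that carbonyl oxide as the α-methoxy hydroperoxide, and the new ketal centre forms as both epimers, which does not matter because step 11 ionises it.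

Step 9
Reactants: 13 (4R)-2-methoxy-4-methyl-12-phenyldodecan-2-yl hydroperoxide
Product: 14 triethyl{[(4R)-2-methoxy-4-methyl-12-phenyldodecan-2-yl]peroxy}silane (C2 epimers)
Conditions: Et3SiCl (1.2 equiv), imidazole (2 equiv), DMF, 0 °C → rt
Reagents that add atoms: chlorotriethylsilane, CC[Si](Cl)(CC)CC
Why: Imidazole-promoted O-silylation of the acidic, nucleophilic hydroperoxide proceeds under non-acidic conditions that keep the monoperoxyketal intact.

Step 10
Reactants: 15 3-methylbut-3-en-1-ol
Product: 16 tert-butyl[(3-methylbut-3-en-1-yl)oxy]diphenylsilane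
Conditions: TBDPSCl (1.05 equiv), imidazole (2 equiv), CH2Cl2, rt
Reagents that add atoms: tert-butylchlorodiphenylsilane, CC(C)(C)[Si](Cl)(c1ccccc1)c1ccccc1
Why: Standard silylation of a primary alcohol gives a bulky, weakly Lewis basic ether that should survive SnCl4 at low temperature and provides a UV handle for the later separation.

Step 11
Reactants: 14 triethyl{[(4R)-2-methoxy-4-methyl-12-phenyldodecan-2-yl]peroxy}silane; 16 tert-butyl[(3-methylbut-3-en-1-yl)oxy]diphenylsilane
Product: 19 tert-butyl{2-[(3S,5R)-3,5-dimethyl-5-[(2R)-2-methyl-10-phenyldecyl]-1,2-dioxolan-3-yl]ethoxy}diphenylsilane, via peroxycarbenium ion 17 (not isolated), via tertiary carbocation 18 (not isolated)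
Conditions: 16 (3 equiv), SnCl4 (1.1 equiv), CH2Cl2, −78 °C; aq NaHCO3; SiO2 chromatography, then preparative HPLC (polysaccharide chiral phase)
Reagents that add atoms: none
Why: SnCl4 abstracts methoxide from either ketal epimer of 14 to give the planar peroxycarbenium ion 17, and the CH2 terminus of the 1,1-disubstituted alkene 16 adds to its carbon (C4–C5), which places the charge on the tertiary carbon C3 in 18. The silylated peroxide oxygen O2 then captures this cation and chloride removes the Et3Si group, so the only ring formed, the 1,2-dioxolane, closes by a five-membered cation–oxygen collapse (O2–C3) and not by a concerted cycloaddition. The closest known reaction type is the Lewis acid-promoted (3+2) annulation of ketone-derived triethylsilyl peroxyketals with simple alkenes, including 1,1-disubstituted ones. C5 is fixed in the C–C bond formation, where only the C2' methyl centre (1,3 to the cationic carbon) differentiates the two faces, and C3 is fixed in the ring closure, where only the small size difference between CH3 and the CH2CH2OSi arm matters. The regiochemistry needed (CH2 to carbon, oxygen to the substituted carbon) is secured by the tertiary cation, and chemoselectivity is secured by the TBDPS ether, whose oxygen could only close a strained oxetane. The diastereoselectivity needed (cis-3,5-dimethyl, 5R relative to 2'R) is not secured by the substrate, so all four ring diastereomers should form in comparable amounts; 19 is then taken out by silica chromatography (cis from trans) and by HPLC on a chiral phase (the two cis isomers, pseudo-enantiomeric in the ring).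

Step 12
Reactants: 19 tert-butyl{2-[(3S,5R)-3,5-dimethyl-5-[(2R)-2-methyl-10-phenyldecyl]-1,2-dioxolan-3-yl]ethoxy}diphenylsilane
Product: 20 2-[(3S,5R)-3,5-dimethyl-5-[(2R)-2-methyl-10-phenyldecyl]-1,2-dioxolan-3-yl]ethan-1-ol
Conditions: TBAF/AcOH (1:1, 2 equiv), THF, 0 °C → rt
Reagents that add atoms: none
Why: Fluoride-driven Si–O cleavage is safe here because neither peroxy carbon bears a hydrogen, so Kornblum–DeLaMare fragmentation is impossible, and the acetic acid buffer avoids a free alkoxide.

Step 13
Reactants: 20 2-[(3S,5R)-3,5-dimethyl-5-[(2R)-2-methyl-10-phenyldecyl]-1,2-dioxolan-3-yl]ethan-1-ol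
Product: 22 2-[(3R,5R)-3,5-dimethyl-5-[(2R)-2-methyl-10-phenyldecyl]-1,2-dioxolan-3-yl]acetic acid, via dioxolanyl acetaldehyde 21 (not isolated)
Conditions: TEMPO (0.2 equiv), PhI(OAc)2 (2.5 equiv), CH2Cl2–H2O, rt
Reagents that add atoms: water, O
Why: Oxoammonium oxidation (TEMPO/BAIB) takes the alcohol through the aldehyde and its hydrate to the acid in a metal-free, weakly acidic medium that neither cleaves the O–O bond nor provokes base-induced β-elimination of the β-peroxy aldehyde, and the quaternary ring centres cannot epimerise.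

## Compound list

1 | (R)-citronellal | C[C@H](CCC=C(C)C)CC=O | starting material
2 | (4R)-4,8-dimethylnon-7-en-2-ol (C2 epimers) | C[C@H](CCC=C(C)C)CC(C)O | intermediate
3 | (4R)-6-(5,5-dimethyl-1,2,4-trioxolan-3-yl)-4-methylhexan-2-ol (secondary ozonide, not isolated) | C[C@H](CCC1OOC(C)(C)O1)CC(C)O | intermediate
4 | (4R)-6-hydroxy-4-methylheptanal (C6 epimers) | C[C@H](CCC=O)CC(C)O | intermediate
5 | (5-bromopentyl)benzene | BrCCCCCc1ccccc1 | starting material
6 | triphenyl(5-phenylpentyl)phosphonium bromide | [Br-].c1ccc(CCCCC[P+](c2ccccc2)(c2ccccc2)c2ccccc2)cc1 | intermediate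
7 | triphenyl(5-phenylpentylidene)phosphorane (ylide, not isolated) | c1ccc(CCCCC=P(c2ccccc2)(c2ccccc2)c2ccccc2)cc1 | intermediate
8 | (4R,7Z)-4-methyl-12-phenyldodec-7-en-2-ol (C2 epimers) | C[C@H](CC/C=C\CCCCc1ccccc1)CC(C)O | intermediate
9 | (4R)-4-methyl-12-phenyldodecan-2-ol (C2 epimers) | C[C@H](CCCCCCCCc1ccccc1)CC(C)O | intermediate
10 | (4R)-4-methyl-12-phenyldodecan-2-one | C[C@H](CCCCCCCCc1ccccc1)CC(C)=O | intermediate
11 | (4R)-2,4-dimethyl-12-phenyldodec-1-ene | C[C@H](CCCCCCCCc1ccccc1)CC(C)=C | intermediate
12 | (4R)-4-methyl-12-phenyldodecan-2-one O-oxide (carbonyl oxide, not isolated) | C[C@H](CCCCCCCCc1ccccc1)CC(C)=[O+][O-] | intermediate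
13 | (4R)-2-methoxy-4-methyl-12-phenyldodecan-2-yl hydroperoxide (C2 epimers) | C[C@H](CCCCCCCCc1ccccc1)CC(C)(OC)OO | intermediate
14 | triethyl{[(4R)-2-methoxy-4-methyl-12-phenyldodecan-2-yl]peroxy}silane (C2 epimers) | C[C@H](CCCCCCCCc1ccccc1)CC(C)(OC)OO[Si](CC)(CC)CC | intermediate
15 | 3-methylbut-3-en-1-ol | C=C(C)CCO | starting material
16 | tert-butyl[(3-methylbut-3-en-1-yl)oxy]diphenylsilane | C=C(C)CCO[Si](c1ccccc1)(c1ccccc1)C(C)(C)C | intermediate
17 | [(4R)-4-methyl-12-phenyldodecan-2-ylidene](triethylsilyloxy)oxonium (peroxycarbenium ion, not isolated) | C[C@H](CCCCCCCCc1ccccc1)CC(C)=[O+]O[Si](CC)(CC)CC | intermediate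
18 | tertiary C3 carbocation after C4–C5 bond formation, C5 configured as in 19 (not isolated) | C[C@H](CCCCCCCCc1ccccc1)C[C@@](C)(OO[Si](CC)(CC)CC)C[C+](C)CCO[Si](c1ccccc1)(c1ccccc1)C(C)(C)C | intermediate
19 | tert-butyl{2-[(3S,5R)-3,5-dimethyl-5-[(2R)-2-methyl-10-phenyldecyl]-1,2-dioxolan-3-yl]ethoxy}diphenylsilane | C[C@H](CCCCCCCCc1ccccc1)C[C@]1(C)C[C@](C)(CCO[Si](c2ccccc2)(c2ccccc2)C(C)(C)C)OO1 | intermediate
20 | 2-[(3S,5R)-3,5-dimethyl-5-[(2R)-2-methyl-10-phenyldecyl]-1,2-dioxolan-3-yl]ethan-1-ol | C[C@H](CCCCCCCCc1ccccc1)C[C@]1(C)C[C@](C)(CCO)OO1 | intermediate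
21 | 2-[(3R,5R)-3,5-dimethyl-5-[(2R)-2-methyl-10-phenyldecyl]-1,2-dioxolan-3-yl]acetaldehyde (not isolated) | C[C@H](CCCCCCCCc1ccccc1)C[C@]1(C)C[C@](C)(CC=O)OO1 | intermediate
22 | 2-[(3R,5R)-3,5-dimethyl-5-[(2R)-2-methyl-10-phenyldecyl]-1,2-dioxolan-3-yl]acetic acid | C[C@H](CCCCCCCCc1ccccc1)C[C@]1(C)C[C@](C)(CC(=O)O)OO1 | target

## Step count and risks

Total step count: 13.
Longest linear sequence: 11 (steps 1, 2, 4–9, 11–13, from (R)-citronellal).

**Risk 1: step 11 (key step).**
- What may go wrong: the tertiary cation may lose a proton or pick up chloride instead of closing. The alkene may oligomerise under SnCl4. Above all, facial and cis/trans selectivity should be poor, so isolating one of four diastereomers may prove impractical.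
- The fallback sets out from 14 and returns at 22; it makes the two ring bonds in separate operations.
- Methyl 3-methylbut-2-enoate is converted (LDA, Me3SiCl, THF, −78 °C) into the silyl dienol ether [(1-methoxy-3-methylbuta-1,3-dien-1-yl)oxy]trimethylsilane F1.
- The γ-CH2 of this reagent attacks the peroxycarbenium ion generated from 14 (SnCl4, CH2Cl2, −78 °C; vinylogous Mukaiyama-type alkylation). This gives methyl (2E,7R)-3,5,7-trimethyl-15-phenyl-5-[(triethylsilyl)peroxy]pentadec-2-enoate F2.
- HF·pyridine releases methyl (2E,7R)-5-hydroperoxy-3,5,7-trimethyl-15-phenylpentadec-2-enoate F3, whose C5 epimers can be separated in open-chain form.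
- Catalytic Et2NH in CF3CH2OH closes the ring by a 5-exo-trig intramolecular peroxy-Michael addition to methyl 2-[(3R,5R)-3,5-dimethyl-5-[(2R)-2-methyl-10-phenyldecyl]-1,2-dioxolan-3-yl]acetate F4.
- This addition is reversible, so the unwanted C3 epimer can be resubmitted and equilibrated.
- LiOH in THF–H2O then gives 22.

**Risk 2: step 8.**
- What may go wrong: the alkene may cleave in the wrong sense, with oxygen retained on the CH2 fragment, which simply returns the ketone. The hydroperoxyketal may revert on silica. Excess ozone may attack the arene.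
- The fallback sets out from 10 and returns at 13, bypassing steps 7 and 8.
- Ketalisation (HC(OMe)3, MeOH, cat. TsOH) gives (4R)-2,2-dimethoxy-4-methyl-12-phenyldodecane F5.
- Acid-catalysed perhydrolysis (ethereal H2O2, cat. CSA, 0 °C) exchanges one methoxy group for OOH. It is stopped before the second exchange.

**Risk 3: step 4.**
- What may go wrong: the basic ylide may enolise the unprotected hydroxy aldehyde or trigger its self-condensation, and hemiacetal oligomerisation may lower conversion.
- The fallback sets out from 4 (and 5) and returns at 9, bypassing steps 3–5. It replaces olefination/hydrogenation by an sp3–sp3 coupling.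
- NaBH4 in MeOH gives (4R)-4-methylheptane-1,6-diol F6.
- Selective tosylation of the primary hydroxyl (TsCl, pyridine, 0 °C) gives (4R)-6-hydroxy-4-methylheptyl 4-methylbenzenesulfonate F7.
- Bromide 5 is converted with Mg in THF into (5-phenylpentyl)magnesium bromide F8.
- F8 (2.5 equiv, one equivalent being consumed by the free hydroxyl) couples with the tosylate under Li2CuCl4 catalysis (Fouquet–Schlosser conditions, THF, −20 °C → rt). This delivers the eight-methylene chain of 9 directly.

## Further compounds

F1 | step 11 | [(1-methoxy-3-methylbuta-1,3-dien-1-yl)oxy]trimethylsilane | C=C(C)C=C(OC)O[Si](C)(C)C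
F2 | step 11 | methyl (2E,7R)-3,5,7-trimethyl-15-phenyl-5-[(triethylsilyl)peroxy]pentadec-2-enoate (C5 epimers) | C[C@H](CCCCCCCCc1ccccc1)CC(C)(OO[Si](CC)(CC)CC)C/C(C)=C/C(=O)OC
F3 | step 11 | methyl (2E,7R)-5-hydroperoxy-3,5,7-trimethyl-15-phenylpentadec-2-enoate (C5 epimers) | C[C@H](CCCCCCCCc1ccccc1)CC(C)(OO)C/C(C)=C/C(=O)OC
F4 | step 11 | methyl 2-[(3R,5R)-3,5-dimethyl-5-[(2R)-2-methyl-10-phenyldecyl]-1,2-dioxolan-3-yl]acetate | C[C@H](CCCCCCCCc1ccccc1)C[C@]1(C)C[C@](C)(CC(=O)OC)OO1
F5 | step 8 | (4R)-2,2-dimethoxy-4-methyl-12-phenyldodecane | C[C@H](CCCCCCCCc1ccccc1)CC(C)(OC)OC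
F6 | step 4 | (4R)-4-methylheptane-1,6-diol (C6 epimers) | C[C@H](CCCO)CC(C)O
F7 | step 4 | (4R)-6-hydroxy-4-methylheptyl 4-methylbenzenesulfonate (C6 epimers) | C[C@H](CCCOS(=O)(=O)c1ccc(C)cc1)CC(C)O
F8 | step 4 | (5-phenylpentyl)magnesium bromide | Br[Mg]CCCCCc1ccccc1
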